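Gamma holds twice the free catalyst of alpha and makes target twice as fast, and the gamma curve stays straight up to 26.2% within the scatter. So my bench rule is that target made equals rate times time, with the rate proportional to free catalyst.

| setting | alpha | eta | gamma | grey | green | violet | ochre |
|---|---|---|---|---|---|---|---|
| substrate | 0.21 M | 0.21 M | 0.21 M | 0.21 M | 0.21 M (fed, over 5.00 h) | 0.21 M | 0.21 M |
| free catalyst | 5.2 mM | 7.3 mM | 11 mM | 5.2 mM | 5.2 mM | 5.2 mM | 5.2 mM |
| remark | run made earlier | run made earlier | run made earlier | everything together in a closed stirred flask, run for 10 h | all but substrate at the start; substrate goes in evenly over 5.00 h, the run ends at 10 h | one stirred flow tank at steady state, fed with the mixture as stated, mean residence time 10 h | a single well-mixed tank run continuously and read at steady state, 100 h in it on average |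
| time |  |  |  | 10 h | 10 h |  |  |

| run | time / h | target / % |
|---|---|---|
| alpha | 0.833 | 1.0 |
| alpha | 2.50 | 4.4 |
| alpha | 5.00 | 11.7 |
| alpha | 8.00 | 17.4 |
| alpha | 10.0 | 22.1 |
| eta | 1.33 | 3.7 |
| eta | 2.50 | 8.9 |
| eta | 4.00 | 11.1 |
| eta | 5.00 | 14.9 |
| eta | 6.00 | 17.8 |
| gamma | 0.500 | 1.7 |
| gamma | 0.833 | 4.2 |
| gamma | 1.50 | 7.2 |
| gamma | 3.00 | 13.7 |
| gamma | 6.00 | 26.2 |

(standard deviation of a reading: 1 percentage point)

- the stated concentrations are those of everything mixed, before any reaction; amounts are the same in each set-up
- the feed brings no volume worth counting
- the earlier runs were made in a closed, stirred flask

* the set-up with the highest amount of target at the outlet or at the end, in percent of the substrate put in ("none" if the first two lie within 2 percentage points) (grey / green / violet / ochre / none)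
* amount of target at the outlet or at the end, in percent of the substrate put in, grey
* amount of target at the outlet or at the end, in percent of the substrate put in, green
* amount of target at the outlet or at the end, in percent of the substrate put in, violet
* amount of target at the outlet or at the end, in percent of the substrate put in, ochre

Alpha's line reaches the whole charge in 45.2 h, which I call the clearing time: the hours that line needs at 5.2 mM of free catalyst. Time divided by clearing time is then the share converted. Grey repeats alpha, so I expect 22.1%. In green the substrate arrives on average 2.50 h late, so the rule gives 16.6% if that delay counts in full.

For a tank I follow one substrate molecule to a fork: it reacts or it leaves, and its chance of reacting is residence time over residence time plus clearing time. That gives 18.1% in violet. Ochre is where the rule stops, since its 100 h is longer than the clearing time by a ratio of 2.21, and a straight line would pass the charge. There the fork gives me 68.9% of the substrate reacted, and the line gives the whole charge.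

The forecast, holding that “the data fit anything from zero to first order”, says 22% for grey, 19% for green, 21% for violet and 85% for ochre, with ochre best.

The flask gives 21.5% for grey, 19.1% for green, 20.7% for violet and 44.2% for ochre, so the best is ochre.

    target + free catalyst ⇌ isomer of the product + free catalyst, rate k1*[free catalyst]*[target] forward; the back reaction follows from the equilibrium constant (K = 2.50, k = 6.22 /M/h)
    catalyst intermediate B → free catalyst + target (k = 5.04 /h)
    substrate + free catalyst → catalyst intermediate A (k = 51.2 /M/h)
    catalyst intermediate A ⇌ catalyst intermediate B (K = 0.650, k = 1.98 /h)

In ochre the substrate stands at 0.0120 M, so nearly all of it has reacted, more than the fork's 68.9%. Target still reads 44.2% because of the passing of target into isomer of the product, and the ochre run with that step struck out gives 93.3%. The neighbour flask, green with 0.021 M of free catalyst, scales to a clearing time of 11.2 h, so with the same delay in full its line reaches 66.9%, and that flask ends with 21.6% of substrate left and 63.8% of target.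

The earlier runs and the new flask are calculated for an exercise; the scatter is artificial.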